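**Plan**
- The target is an achiral flavonol. The last bonds cut are the C8–C(quaternary) bond of the 1,1-dimethylallyl group and the C3'–CH and O4'–CMe2 bonds of the pyran.
- These cuts are possible because C8 of ring A lies ortho to O7, and the pyran CH carbon on C3' of ring B lies ortho to O4' while the other ortho position, C5', is blocked by oxygen. Both carbon units can therefore be delivered from ether oxygens: a 7-O-prenyl ether and a 4'-O-(2-methylbut-3-yn-2-yl) ether.
- Ring C is cut next at O1–C2 and C3–OH (oxidative cyclisation of a 2'-hydroxychalcone), and the chalcone at its Cα=Cβ bond (aldol condensation of a ring A acetophenone with a ring B benzaldehyde).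
- The 2'-prenyl group comes from a Stille coupling on a bromobenzaldehyde, and all ethers from O-alkylations ranked by phenol acidity.
- Forward order: ring A ketone (2 steps) and ring B aldehyde (4 steps), then chalcone, ring C, 3-O-protection, one thermolysis that closes the pyran and moves the C5 unit to C8, and MOM removal.
- Stereochemistry: the target has no stereocentre; only the E-chalcone geometry (thermodynamic) and the ring-imposed cis pyran alkene arise.

Key step: step 10

Remark on the chemistry: the sp3 centres of the dihydroflavonol and of the two cyclohexadienone intermediates are transient and racemic; flavone numbering with primed ring B positions is used from the chalcone cyclisation onward; MOM = methoxymethyl.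

**Route**

Step 1
Reactants: 1 2,4,6-trihydroxyacetophenone; 2 prenyl bromide (1-bromo-3-methylbut-2-ene)
Product: 3 1-[2,6-dihydroxy-4-(3-methylbut-2-enyloxy)phenyl]ethanone
Conditions: 2 (1.0 equiv), K2CO3 (1.1 equiv), acetone, reflux
Reagents that add atoms: none
Why: Williamson O-alkylation should occur at the 4-hydroxyl, the only phenol not chelated to the acetyl carbonyl and the most acidic one, so one equivalent of weak base and bromide should give the mono-ether.

Step 2
Reactants: 3 1-[2,6-dihydroxy-4-(3-methylbut-2-enyloxy)phenyl]ethanone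
Product: 4 1-[2-hydroxy-6-(methoxymethoxy)-4-(3-methylbut-2-enyloxy)phenyl]ethanone
Conditions: MOMCl (1.05 equiv), i-Pr2NEt, CH2Cl2, 0 °C
Reagents that add atoms: chloromethyl methyl ether, COCCl
Why: O-alkylation to the MOM acetal on one of the two equivalent ortho phenols should stop at the mono-ether, because the remaining hydroxyl is then locked in the hydrogen-bonded chelate with the ketone.

Step 3
Reactants: 5 2-bromo-4,5-dimethoxybenzaldehyde
Product: 6 2-bromo-4,5-dihydroxybenzaldehyde
Conditions: BBr3 (3 equiv), CH2Cl2, −78 °C to rt; then H2O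
Reagents that add atoms: none
Why: Lewis-acid cleavage of aryl methyl ethers with BBr3 is standard for dimethoxybenzaldehydes and should leave the formyl group and the aryl bromide intact.

Step 4
Reactants: 6 2-bromo-4,5-dihydroxybenzaldehyde; 7 3-chloro-3-methylbut-1-yne
Product: 8 2-bromo-5-hydroxy-4-(2-methylbut-3-yn-2-yloxy)benzaldehyde
Conditions: 7 (1.2 equiv), DBU (1.1 equiv), CuCl2·2H2O (1 mol%), MeCN, 0 °C
Reagents that add atoms: none
Why: Copper-catalysed O-alkylation of a phenoxide with a tertiary propargylic chloride should take place at the 4-hydroxyl, since one equivalent of base ionises only the phenol para to the formyl group, which is markedly more acidic than its meta neighbour.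

Step 5
Reactants: 8 2-bromo-5-hydroxy-4-(2-methylbut-3-yn-2-yloxy)benzaldehyde
Product: 9 2-bromo-5-(methoxymethoxy)-4-(2-methylbut-3-yn-2-yloxy)benzaldehyde
Conditions: MOMCl (1.3 equiv), i-Pr2NEt, CH2Cl2, 0 °C to rt
Reagents that add atoms: chloromethyl methyl ether, COCCl
Why: MOM ether formation by O-alkylation of the single remaining phenol is routine and is compatible with the aldehyde, the aryl bromide and the terminal alkyne.

Step 6
Reactants: 9 2-bromo-5-(methoxymethoxy)-4-(2-methylbut-3-yn-2-yloxy)benzaldehyde; 10 tributyl(3-methylbut-2-enyl)stannane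
Product: 11 5-(methoxymethoxy)-4-(2-methylbut-3-yn-2-yloxy)-2-(3-methylbut-2-enyl)benzaldehyde
Conditions: 10 (1.3 equiv), Pd(PPh3)4 (5 mol%), DMF, 85 °C, degassed
Reagents that add atoms: none
Why: Stille cross-coupling at the aryl bromide, activated towards zerovalent palladium by the ortho formyl group, should transfer the prenyl unit through its unsubstituted CH2 terminus, and the base-free, copper-free medium should spare the terminal alkyne and stay below the temperature at which the propargyl ether rearranges.

Step 7
Reactants: 4 1-[2-hydroxy-6-(methoxymethoxy)-4-(3-methylbut-2-enyloxy)phenyl]ethanone; 11 5-(methoxymethoxy)-4-(2-methylbut-3-yn-2-yloxy)-2-(3-methylbut-2-enyl)benzaldehyde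
Product: 12 (E)-1-[2-hydroxy-6-(methoxymethoxy)-4-(3-methylbut-2-enyloxy)phenyl]-3-[5-(methoxymethoxy)-4-(2-methylbut-3-yn-2-yloxy)-2-(3-methylbut-2-enyl)phenyl]prop-2-en-1-one
Conditions: KOH (excess), EtOH–H2O, rt
Reagents that add atoms: none
Why: Claisen–Schmidt condensation of the methyl ketone with the non-enolisable aldehyde should give the E-chalcone under thermodynamic control, and every ether present is stable to hydroxide.

Step 8
Reactants: 12 the E-chalcone of step 7
Product: 14 3-hydroxy-5-(methoxymethoxy)-7-(3-methylbut-2-enyloxy)-2-[5-(methoxymethoxy)-4-(2-methylbut-3-yn-2-yloxy)-2-(3-methylbut-2-enyl)phenyl]chromen-4-one, via trans-dihydroflavonol 13 (not isolated)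
Conditions: 30% aq H2O2, NaOH, MeOH–THF, 0 °C to rt
Reagents that add atoms: hydrogen peroxide, OO
Why: In this Algar–Flynn–Oyamada oxidation the 2'-phenoxide should close 6-endo onto the enone β-carbon while hydroperoxide supplies the C3 oxygen to give the racemic 2,3-trans dihydroflavonol 13 (both substituents equatorial), which alkaline peroxide dehydrogenates to the flavonol, and nucleophilic alkaline H2O2 does not attack the isolated prenyl alkenes or the alkyne.

Step 9
Reactants: 14 the 3-hydroxyflavone of step 8
Product: 15 3,5-bis(methoxymethoxy)-7-(3-methylbut-2-enyloxy)-2-[5-(methoxymethoxy)-4-(2-methylbut-3-yn-2-yloxy)-2-(3-methylbut-2-enyl)phenyl]chromen-4-one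
Conditions: MOMCl (2 equiv), i-Pr2NEt, CH2Cl2, 0 °C to rt
Reagents that add atoms: chloromethyl methyl ether, COCCl
Why: O-alkylation of the acidic, only weakly chelated 3-hydroxyl of a flavonol to its MOM ether is routine and removes the last free hydroxyl before the thermolysis.

Step 10
Reactants: 15 the 7-O-prenyl 4'-O-(2-methylbut-3-yn-2-yl) tris-MOM flavone of step 9
Product: 21 8-(2-methylbut-3-en-2-yl)-7-hydroxy-3,5-bis(methoxymethoxy)-2-[8-(methoxymethoxy)-2,2-dimethyl-5-(3-methylbut-2-enyl)-2H-chromen-6-yl]chromen-4-one (3,5,5'-tri-O-MOM broussoflavonol D), via allenyl dienone 16 (not isolated), via allenylphenol 17 (not isolated), via ortho-quinone methide 18 (not isolated), via chromene prenyl ether 19 (not isolated), via C8 dienone 20 (not isolated)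
Conditions: PhNEt2 (0.05 M), 190–200 °C, argon, sealed vessel
Reagents that add atoms: none
Why: Heat first triggers the aromatic propargyl Claisen [3,3] shift of the 4'-ether to the C3' allenyl dienone 16, which tautomerises to allenylphenol 17, relays the phenolic hydrogen by a [1,5] shift to the central allene carbon to give the Z ortho-quinone methide 18 and closes the six-membered pyran by thermal disrotatory oxa-6π electrocyclisation (O4' onto CMe2), giving 19. At the same temperature the 7-O-prenyl ether undergoes the aromatic Claisen [3,3] shift with allyl inversion to the C8 dienone 20, and enolisation of 20 restores ring A as the 7-phenol with the quaternary 1,1-dimethylallyl carbon on C8. The closest known reaction types are the thermal conversion of aryl 1,1-dimethylpropargyl ethers into 2,2-dimethyl-2H-chromenes and the Claisen rearrangement of 7-prenyloxychromones to 8-(1,1-dimethylallyl)-7-hydroxychromones in hot N,N-diethylaniline. No stereocentre is created, since the sp3 carbons of 16 and 20 are lost on tautomerisation and the pyran alkene is cis by ring constraint. The selectivity required is C3' over C5' on ring B and C8 over C6 on ring A: C5' carries the MOM ether and cannot rearomatise, while C8 is favoured by the greater double-bond character of C7–C8 in a 5-O-alkylated chromone and by crowding of C6 by the neighbouring 5-O-MOM group. Both cascades are unimolecular and reagent-free, the basic solvent keeps acid-promoted cyclisation of the new ortho-allylphenol in check, and the order of the two events (pyran first, as the tertiary propargyl ether should react at the lower temperature) does not change the product.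

Step 11
Reactants: 21 3,5,5'-tri-O-MOM broussoflavonol D
Product: 22 broussoflavonol D
Conditions: aq HCl (about 1.5 M in the mixture), MeOH, 45 °C
Reagents that add atoms: none
Why: Acid-catalysed acetal exchange of the three MOM ethers with methanol should release the 3-, 5- and 5'-hydroxyls, and dilute acid at mild temperature is expected to leave the prenyl, 1,1-dimethylallyl and chromene alkenes untouched.

**Compound list**
1 | 2,4,6-trihydroxyacetophenone | CC(=O)c1c(O)cc(O)cc1O | starting material
2 | prenyl bromide (1-bromo-3-methylbut-2-ene) | CC(C)=CCBr | starting material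
3 | 1-[2,6-dihydroxy-4-(3-methylbut-2-enyloxy)phenyl]ethanone | CC(=O)c1c(O)cc(OCC=C(C)C)cc1O | intermediate
4 | 1-[2-hydroxy-6-(methoxymethoxy)-4-(3-methylbut-2-enyloxy)phenyl]ethanone | CC(=O)c1c(O)cc(OCC=C(C)C)cc1OCOC | intermediate
5 | 2-bromo-4,5-dimethoxybenzaldehyde | COc1cc(Br)c(C=O)cc1OC | starting material
6 | 2-bromo-4,5-dihydroxybenzaldehyde | O=Cc1cc(O)c(O)cc1Br | intermediate
7 | 3-chloro-3-methylbut-1-yne | C#CC(C)(C)Cl | starting material
8 | 2-bromo-5-hydroxy-4-(2-methylbut-3-yn-2-yloxy)benzaldehyde | C#CC(C)(C)Oc1cc(Br)c(C=O)cc1O | intermediate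
9 | 2-bromo-5-(methoxymethoxy)-4-(2-methylbut-3-yn-2-yloxy)benzaldehyde | C#CC(C)(C)Oc1cc(Br)c(C=O)cc1OCOC | intermediate
10 | tributyl(3-methylbut-2-enyl)stannane | CC(C)=CC[Sn](CCCC)(CCCC)CCCC | starting material
11 | 5-(methoxymethoxy)-4-(2-methylbut-3-yn-2-yloxy)-2-(3-methylbut-2-enyl)benzaldehyde | C#CC(C)(C)Oc1cc(CC=C(C)C)c(C=O)cc1OCOC | intermediate
12 | (E)-1-[2-hydroxy-6-(methoxymethoxy)-4-(3-methylbut-2-enyloxy)phenyl]-3-[5-(methoxymethoxy)-4-(2-methylbut-3-yn-2-yloxy)-2-(3-methylbut-2-enyl)phenyl]prop-2-en-1-one | CC(C)=CCOc1cc(O)c(C(=O)/C=C/c2cc(OCOC)c(OC(C)(C)C#C)cc2CC=C(C)C)c(OCOC)c1 | intermediate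
13 | racemic 2,3-trans-3-hydroxy-5-(methoxymethoxy)-7-(3-methylbut-2-enyloxy)-2-[5-(methoxymethoxy)-4-(2-methylbut-3-yn-2-yloxy)-2-(3-methylbut-2-enyl)phenyl]chroman-4-one (2R,3R enantiomer drawn) | O=C1c2c(OCOC)cc(OCC=C(C)C)cc2O[C@H](c2cc(OCOC)c(OC(C)(C)C#C)cc2CC=C(C)C)[C@H]1O | intermediate
14 | 3-hydroxy-5-(methoxymethoxy)-7-(3-methylbut-2-enyloxy)-2-[5-(methoxymethoxy)-4-(2-methylbut-3-yn-2-yloxy)-2-(3-methylbut-2-enyl)phenyl]chromen-4-one | CC(C)=CCOc1cc(OCOC)c2c(=O)c(O)c(-c3cc(OCOC)c(OC(C)(C)C#C)cc3CC=C(C)C)oc2c1 | intermediate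
15 | 3,5-bis(methoxymethoxy)-7-(3-methylbut-2-enyloxy)-2-[5-(methoxymethoxy)-4-(2-methylbut-3-yn-2-yloxy)-2-(3-methylbut-2-enyl)phenyl]chromen-4-one | CC(C)=CCOc1cc(OCOC)c2c(=O)c(OCOC)c(-c3cc(OCOC)c(OC(C)(C)C#C)cc3CC=C(C)C)oc2c1 | intermediate
16 | allenyl dienone: ring B of 15 as a racemic cyclohexa-2,4-dienone with C4'=O and C3' carrying H and a 3-methylbuta-1,2-dienyl group | CC(C)=CCOc1cc(OCOC)c2c(=O)c(OCOC)c(C3=C(CC=C(C)C)C(C=C=C(C)C)C(=O)C(OCOC)=C3)oc2c1 | intermediate
17 | allenylphenol: 4'-hydroxy-3'-(3-methylbuta-1,2-dienyl) flavone with the 7-O-prenyl ether intact | CC(C)=CCOc1cc(OCOC)c2c(=O)c(OCOC)c(-c3cc(OCOC)c(O)c(C=C=C(C)C)c3CC=C(C)C)oc2c1 | intermediate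
18 | ortho-quinone methide: ring B with C4'=O and a Z exocyclic C3'=CH–CH=CMe2 unit | CC(C)=CCOc1cc(OCOC)c2c(=O)c(OCOC)c(C3=C(CC=C(C)C)/C(=C/C=C(C)C)C(=O)C(OCOC)=C3)oc2c1 | intermediate
19 | chromene prenyl ether: 3,5-bis(methoxymethoxy)-7-(3-methylbut-2-enyloxy)-2-[8-(methoxymethoxy)-2,2-dimethyl-5-(3-methylbut-2-enyl)-2H-chromen-6-yl]chromen-4-one | CC(C)=CCOc1cc(OCOC)c2c(=O)c(OCOC)c(-c3cc(OCOC)c4c(c3CC=C(C)C)C=CC(C)(C)O4)oc2c1 | intermediate
20 | C8 dienone: racemic 8-(2-methylbut-3-en-2-yl)-8H-chromene-4,7-dione tautomer of 21 | C=CC(C)(C)C1C(=O)C=C(OCOC)C2=C1OC(c1cc(OCOC)c3c(c1CC=C(C)C)C=CC(C)(C)O3)=C(OCOC)C2=O | intermediate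
21 | 3,5,5'-tri-O-MOM broussoflavonol D (free 7-hydroxyl, 8-(2-methylbut-3-en-2-yl), ring B 2,2-dimethylpyran) | C=CC(C)(C)c1c(O)cc(OCOC)c2c(=O)c(OCOC)c(-c3cc(OCOC)c4c(c3CC=C(C)C)C=CC(C)(C)O4)oc12 | intermediate
22 | broussoflavonol D | C=CC(C)(C)c1c(O)cc(O)c2c(=O)c(O)c(-c3cc(O)c4c(c3CC=C(C)C)C=CC(C)(C)O4)oc12 | target

**Count**
Total steps: 11. Longest linear sequence: 9 steps (5 → 6 → 8 → 9 → 11 → 12 → 14 → 15 → 21 → 22); the ring A branch (1 → 3 → 4) joins at step 7.

**Steps most likely to fail**

Step 10. Because both cascades are run at the temperature the slower one needs, the freshly formed ortho-(1,1-dimethylallyl)phenol may react further (abnormal Claisen isomerisation or ring closure onto O7), and discrimination between C8 and C6 may erode on long heating. The fallback sets out from 15 and separates the two events. Heating 15 in xylene at about 135 °C should complete only the ring B cascade and allow the chromene prenyl ether 19 to be isolated. Compound 19 would then be rearranged in N,N-diethylaniline at 190 °C in the presence of acetic anhydride and NaOAc, so that the 7-phenol is captured as it forms, giving the 7-O-acetate of 3,5,5'-tri-O-MOM broussoflavonol D F1. Brief methanolysis of F1 with catalytic K2CO3 in MeOH at 0 °C should cleave the aryl acetate and return to the route at 21.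

Step 8. The phenoxide may close in the five-membered mode onto the α-carbon during the peroxide oxidation, giving an aurone instead of the flavonol; the 6'-alkoxy group and the twisted, ortho-substituted ring B both favour this. The fallback sets out from 12 and closes the six-membered ring before any oxidant is present. NaOAc in refluxing EtOH should isomerise the chalcone by oxa-Michael addition to the racemic flavanone 5-(methoxymethoxy)-7-(3-methylbut-2-enyloxy)-2-[5-(methoxymethoxy)-4-(2-methylbut-3-yn-2-yloxy)-2-(3-methylbut-2-enyl)phenyl]chroman-4-one F2. Its potassium enolate (KN(SiMe3)2, 1.05 equiv, THF, −78 °C; the ketone is far more acidic than the alkyne) would be hydroxylated with 2-(phenylsulfonyl)-3-phenyloxaziridine, an oxidant that leaves the isolated alkenes alone. This rejoins the route at 13, which is then dehydrogenated to 14 by the alkaline hydrogen peroxide of step 8. Any enolate that ring-opens simply regenerates 12 and can be recycled.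

Step 6. The free terminal alkyne or the tertiary propargylic C–O bond may engage zerovalent palladium (alkyne coupling, ionisation of the propargyl ether) in competition with the cross-coupling. The fallback sets out from 6 and installs the prenyl group before any alkyne is present. Double protection (MOMCl, i-Pr2NEt) gives 2-bromo-4,5-bis(methoxymethoxy)benzaldehyde F3. The same Stille coupling with 10 then gives 4,5-bis(methoxymethoxy)-2-(3-methylbut-2-enyl)benzaldehyde F4. Dilute HCl in MeOH–THF removes both acetals to give 4,5-dihydroxy-2-(3-methylbut-2-enyl)benzaldehyde F5. The acidity-controlled propargylation of step 4 (7, DBU, catalytic CuCl2·2H2O, MeCN, 0 °C) gives 5-hydroxy-4-(2-methylbut-3-yn-2-yloxy)-2-(3-methylbut-2-enyl)benzaldehyde F6. MOM protection of F6 returns to the route at 11.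

**Further compounds**
F1 | step 10 | 7-O-acetyl-3,5,5'-tri-O-MOM broussoflavonol D | C=CC(C)(C)c1c(OC(C)=O)cc(OCOC)c2c(=O)c(OCOC)c(-c3cc(OCOC)c4c(c3CC=C(C)C)C=CC(C)(C)O4)oc12
F2 | step 8 | racemic 5-(methoxymethoxy)-7-(3-methylbut-2-enyloxy)-2-[5-(methoxymethoxy)-4-(2-methylbut-3-yn-2-yloxy)-2-(3-methylbut-2-enyl)phenyl]chroman-4-one | O=C1CC(c2cc(OCOC)c(OC(C)(C)C#C)cc2CC=C(C)C)Oc2cc(OCC=C(C)C)cc(OCOC)c21
F3 | step 6 | 2-bromo-4,5-bis(methoxymethoxy)benzaldehyde | O=Cc1cc(OCOC)c(OCOC)cc1Br
F4 | step 6 | 4,5-bis(methoxymethoxy)-2-(3-methylbut-2-enyl)benzaldehyde | CC(C)=CCc1cc(OCOC)c(OCOC)cc1C=O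
F5 | step 6 | 4,5-dihydroxy-2-(3-methylbut-2-enyl)benzaldehyde | CC(C)=CCc1cc(O)c(O)cc1C=O
F6 | step 6 | 5-hydroxy-4-(2-methylbut-3-yn-2-yloxy)-2-(3-methylbut-2-enyl)benzaldehyde | C#CC(C)(C)Oc1cc(CC=C(C)C)c(C=O)cc1O
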